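**Retrosynthetic overview**

1. The target is a 3,3''-biflavanone: a cis-(2S,3S) 4'-O-methyl half (A, unprimed locants) and a trans-(2''R,3''S) 4'''-hydroxy half (B, doubly primed). The enabling feature is that C3 and C3'' are the α-carbons of the two pyranone carbonyls C4=O and C4''=O (a 1,4-diketone spanning the two chroman-4-one C rings), each flanked by an aryl-bearing C2 stereocentre.
2. Key disconnection C3–C3'': an electrophilic C3 radical of A, made oxidisable by a temporary 3-CO2tBu group (1,3-dicarbonyl), adds to the C3''=C4'' enol silane of B anti to its C2'' aryl group (sets 3''S, trans unit).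
3. The ester is then removed: decarboxylation gives the C3=C4 enol of A, and kinetic ketonisation anti to the 2-anisyl group sets the contra-thermodynamic cis-2,3 unit. Neutral hydrogenolysis of five benzyl ethers ends the route.
4. Both halves come from one β-keto ester (from phloroacetophenone) by Knoevenagel condensation and catalytic enantioselective oxa-Michael cyclisation with pseudoenantiomeric cinchona thioureas (2S for A, 2R for B).
5. Ring order: pyranone ring of A (step 4), pyranone ring of B (step 6), then union of the two bicycles (step 8); all benzene rings are bought.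

Key step: step 8

Remark: the cinchona thiourea that gives the 2S series is used in step 4, and its pseudoenantiomer, for the 2R series, in step 6.
Remark: in 12–14 the CIP label at C2 of the A half reads R only because C3 outranks the aryl group there; the spatial arrangement is that of (2S)-6 throughout. Minor enantiomers of 6 and 11 should end up in diastereomers of 12, removable by chromatography at that stage.

**Step 1**
Reactants: 1 2',4',6'-trihydroxyacetophenone
Product: 2 1-[2,4-bis(benzyloxy)-6-hydroxyphenyl]ethanone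
Conditions: BnBr (2.05 equiv), K2CO3 (2.2 equiv), DMF, 0 °C to rt
Reagents that add atoms: benzyl bromide, BrCc1ccccc1
Why: Williamson etherification in which the hydroxyl hydrogen-bonded to the acetyl carbonyl is the least nucleophilic and should stay free when two equivalents of benzyl bromide are used.

**Step 2**
Reactants: 2 1-[2,4-bis(benzyloxy)-6-hydroxyphenyl]ethanone
Product: 3 tert-butyl 3-[2,4-bis(benzyloxy)-6-hydroxyphenyl]-3-oxopropanoate
Conditions: LiHMDS (3.2 equiv), THF, –78 °C; Boc2O (1.1 equiv), –78 to 0 °C; 1 M HCl quench at 0 °C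
Reagents that add atoms: di-tert-butyl dicarbonate, CC(C)(C)OC(=O)OC(=O)OC(C)(C)C
Why: Claisen-type C-acylation of the phenoxide/enolate dianion (any O-Boc carbonate formed should converge on the same product by Baker–Venkataraman-type acyl transfer), the third equivalent of base deprotonating the product, and the bulky tert-butyl ester resisting lactonisation to a 4-hydroxycoumarin.

**Step 3**
Reactants: 3 tert-butyl 3-[2,4-bis(benzyloxy)-6-hydroxyphenyl]-3-oxopropanoate; 4 4-methoxybenzaldehyde
Product: 5 tert-butyl 2-[2,4-bis(benzyloxy)-6-hydroxybenzoyl]-3-(4-methoxyphenyl)prop-2-enoate (E/Z mixture)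
Conditions: piperidine (10 mol %), AcOH (10 mol %), 4 Å MS, toluene, rt
Reagents that add atoms: none
Why: Knoevenagel condensation of the active methylene with a non-enolisable aldehyde under piperidinium acetate catalysis with removal of water, the alkene geometry being irrelevant because the double bond is consumed in step 4.

**Step 4**
Reactants: 5 tert-butyl 2-[2,4-bis(benzyloxy)-6-hydroxybenzoyl]-3-(4-methoxyphenyl)prop-2-enoate
Product: 6 tert-butyl (2S,3R)-5,7-bis(benzyloxy)-2-(4-methoxyphenyl)-4-oxochromane-3-carboxylate (trans keto form, in equilibrium with its enol)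
Conditions: quinine- or quinidine-derived 3,5-bis(trifluoromethyl)phenyl thiourea (10 mol %; the pseudoenantiomer that delivers the 2S ester), toluene, –25 °C
Reagents that add atoms: none
Why: Catalytic enantioselective intramolecular oxa-Michael addition (6-endo-trig) to an alkylidene β-keto ester, in which the thiourea binds the 1,3-dicarbonyl and the quinuclidine delivers the phenol to one face of the benzylidene carbon, setting C2 (S), while the labile C3 settles as the trans keto/enol mixture.

**Step 5**
Reactants: 3 tert-butyl 3-[2,4-bis(benzyloxy)-6-hydroxyphenyl]-3-oxopropanoate; 7 4-(benzyloxy)benzaldehyde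
Product: 8 tert-butyl 3-[4-(benzyloxy)phenyl]-2-[2,4-bis(benzyloxy)-6-hydroxybenzoyl]prop-2-enoate (E/Z mixture)
Conditions: piperidine (10 mol %), AcOH (10 mol %), 4 Å MS, toluene, rt
Reagents that add atoms: none
Why: The same Knoevenagel condensation as in step 3, applied to the aldehyde that carries the later 4'''-hydroxyl as its benzyl ether.

**Step 6**
Reactants: 8 tert-butyl 3-[4-(benzyloxy)phenyl]-2-[2,4-bis(benzyloxy)-6-hydroxybenzoyl]prop-2-enoate
Product: 10 (2R)-5,7-bis(benzyloxy)-2-[4-(benzyloxy)phenyl]chroman-4-one, via cyclised tert-butyl ester 9 (not isolated)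
Conditions: quinine- or quinidine-derived 3,5-bis(trifluoromethyl)phenyl thiourea (10 mol %; the pseudoenantiomer that delivers the 2R ester), toluene, –25 °C; then TsOH·H2O (20 mol %), 80 °C
Reagents that add atoms: none
Why: The enantioselective oxa-Michael cyclisation of step 4 run with the pseudoenantiomeric catalyst sets C2 (R), and acid-mediated loss of isobutene followed by decarboxylation of the β-keto acid in the same pot should give the flavanone without touching C2.

**Step 7**
Reactants: 10 (2R)-5,7-bis(benzyloxy)-2-[4-(benzyloxy)phenyl]chroman-4-one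
Product: 11 {[(2R)-5,7-bis(benzyloxy)-2-[4-(benzyloxy)phenyl]-2H-chromen-4-yl]oxy}(tert-butyl)dimethylsilane
Conditions: TBSOTf (1.3 equiv), Et3N (2.0 equiv), CH2Cl2, 0 °C; filtration through Et3N-deactivated silica
Reagents that add atoms: tert-butyldimethylsilyl trifluoromethanesulfonate, CC(C)(C)[Si](C)(C)OS(=O)(=O)C(F)(F)F
Why: Soft enolisation (silyl triflate/amine) forms the silyl enol ether through the O-silyl oxocarbenium ion, avoiding a free enolate that could open the pyranone ring by E1cB loss of phenoxide, so C2'' stays untouched.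

**Step 8**
Reactants: 6 tert-butyl (2S,3R)-5,7-bis(benzyloxy)-2-(4-methoxyphenyl)-4-oxochromane-3-carboxylate; 11 {[(2R)-5,7-bis(benzyloxy)-2-[4-(benzyloxy)phenyl]-2H-chromen-4-yl]oxy}(tert-butyl)dimethylsilane (1.5 equiv)
Product: 12 tert-butyl (2R,3S)-5,7-bis(benzyloxy)-3-{(2R,3S)-5,7-bis(benzyloxy)-2-[4-(benzyloxy)phenyl]-4-oxochroman-3-yl}-2-(4-methoxyphenyl)-4-oxochromane-3-carboxylate
Conditions: Mn(OAc)3·2H2O (2.2 equiv), degassed MeCN/AcOH (10:1), 0 °C to rt; aq. NaHCO3 work-up
Reagents that add atoms: none
Why: Mn(III) should oxidise only the enolised β-keto ester 6 (inner-sphere, via its Mn(III) enolate) to the electrophilic tertiary C3 radical, which adds to the electron-rich C3''=C4'' enol silane of 11; the resulting α-siloxy benzylic radical is oxidised by the second Mn(III) to a silyloxocarbenium ion that loses silicon to give the C4'' ketone. The closest known reaction type is the Mn(OAc)3- or CAN-mediated oxidative addition of 1,3-dicarbonyl compounds to silyl enol ethers and enol acetates giving 1,4-dicarbonyls, including α-substituted β-keto esters that form quaternary centres. No ring is closed; the step joins the two preformed chromanone halves through the C3–C3'' bond. C3'' is set by the C2'' aryl group of 11, which sits pseudoaxial on the 2H-chromene and directs attack to the opposite face (2'',3''-trans, 3''S, also the more stable arrangement of this epimerisable centre), whereas the quaternary C3 is expected to form anti to the 2-anisyl group but its configuration is inconsequential because it is erased in step 9. The selectivity the step needs is cross- over homo-coupling, secured by polarity matching: the 1,3-dicarbonyl is the only partner that Mn(III) oxidises and its radical is electrophilic, while the enol silane is the only nucleophilic alkene and is used in excess. The tert-butyl ester is thus the activating group that makes C3 a radical precursor here and the handle for setting the cis unit afterwards.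

**Step 9**
Reactants: 12 tert-butyl (2R,3S)-5,7-bis(benzyloxy)-3-{(2R,3S)-5,7-bis(benzyloxy)-2-[4-(benzyloxy)phenyl]-4-oxochroman-3-yl}-2-(4-methoxyphenyl)-4-oxochromane-3-carboxylate
Product: 15 (2S,3S)-5,7-bis(benzyloxy)-3-{(2R,3S)-5,7-bis(benzyloxy)-2-[4-(benzyloxy)phenyl]-4-oxochroman-3-yl}-2-(4-methoxyphenyl)chroman-4-one, via β-keto acid 13 (not isolated), via enol 14 (not isolated)
Conditions: TFA/CH2Cl2 (1:5), 0 °C; cold evaporation; toluene, 40 °C; neutral work-up
Reagents that add atoms: none
Why: Acidolysis of the tert-butyl ester and decarboxylation of the β-keto acid through the cyclic six-membered transition state give the C3=C4 enol, whose kinetic (Zimmerman-type) ketonisation should deliver the proton to C3 anti to the 2-anisyl group (pseudoaxial to avoid A(1,2) strain with the C3 substituent), placing H-3 trans to the aryl group and hence the C3 substituent cis to it (2S,3S).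

**Step 10**
Reactants: 15 (2S,3S)-5,7-bis(benzyloxy)-3-{(2R,3S)-5,7-bis(benzyloxy)-2-[4-(benzyloxy)phenyl]-4-oxochroman-3-yl}-2-(4-methoxyphenyl)chroman-4-one
Product: 16 (2S,3S)-5,7-dihydroxy-3-[(2R,3S)-5,7-dihydroxy-2-(4-hydroxyphenyl)-4-oxochroman-3-yl]-2-(4-methoxyphenyl)chroman-4-one (target)
Conditions: H2 (1 atm), 10% Pd/C, EtOAc/MeOH (1:1), rt, stopped at full debenzylation
Reagents that add atoms: none
Why: Hydrogenolysis of the five benzyl ethers under neutral conditions should leave the epimerisable cis-2,3 unit, the cyclic benzylic C2–O bonds and the aryl ketones intact.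

**Compound list**

1 | 2',4',6'-trihydroxyacetophenone | CC(=O)c1c(O)cc(O)cc1O | starting material
2 | 1-[2,4-bis(benzyloxy)-6-hydroxyphenyl]ethanone | CC(=O)c1c(O)cc(OCc2ccccc2)cc1OCc1ccccc1 | intermediate
3 | tert-butyl 3-[2,4-bis(benzyloxy)-6-hydroxyphenyl]-3-oxopropanoate | CC(C)(C)OC(=O)CC(=O)c1c(O)cc(OCc2ccccc2)cc1OCc1ccccc1 | intermediate
4 | 4-methoxybenzaldehyde | COc1ccc(C=O)cc1 | starting material
5 | tert-butyl 2-[2,4-bis(benzyloxy)-6-hydroxybenzoyl]-3-(4-methoxyphenyl)prop-2-enoate (E/Z mixture) | COc1ccc(C=C(C(=O)OC(C)(C)C)C(=O)c2c(O)cc(OCc3ccccc3)cc2OCc2ccccc2)cc1 | intermediate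
6 | tert-butyl (2S,3R)-5,7-bis(benzyloxy)-2-(4-methoxyphenyl)-4-oxochromane-3-carboxylate (trans keto form; C3 labile via the enol) | COc1ccc([C@H]2Oc3cc(OCc4ccccc4)cc(OCc4ccccc4)c3C(=O)[C@@H]2C(=O)OC(C)(C)C)cc1 | intermediate
7 | 4-(benzyloxy)benzaldehyde | O=Cc1ccc(OCc2ccccc2)cc1 | starting material
8 | tert-butyl 3-[4-(benzyloxy)phenyl]-2-[2,4-bis(benzyloxy)-6-hydroxybenzoyl]prop-2-enoate (E/Z mixture) | CC(C)(C)OC(=O)C(=Cc1ccc(OCc2ccccc2)cc1)C(=O)c1c(O)cc(OCc2ccccc2)cc1OCc1ccccc1 | intermediate
9 | tert-butyl (2R,3S)-5,7-bis(benzyloxy)-2-[4-(benzyloxy)phenyl]-4-oxochromane-3-carboxylate (trans keto form, not isolated) | CC(C)(C)OC(=O)[C@@H]1C(=O)c2c(OCc3ccccc3)cc(OCc3ccccc3)cc2O[C@H]1c1ccc(OCc2ccccc2)cc1 | intermediate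
10 | (2R)-5,7-bis(benzyloxy)-2-[4-(benzyloxy)phenyl]chroman-4-one | C1C(=O)c2c(OCc3ccccc3)cc(OCc3ccccc3)cc2O[C@H]1c1ccc(OCc2ccccc2)cc1 | intermediate
11 | {[(2R)-5,7-bis(benzyloxy)-2-[4-(benzyloxy)phenyl]-2H-chromen-4-yl]oxy}(tert-butyl)dimethylsilane | CC(C)(C)[Si](C)(C)OC1=C[C@H](c2ccc(OCc3ccccc3)cc2)Oc2cc(OCc3ccccc3)cc(OCc3ccccc3)c12 | intermediate
12 | tert-butyl (2R,3S)-5,7-bis(benzyloxy)-3-{(2R,3S)-5,7-bis(benzyloxy)-2-[4-(benzyloxy)phenyl]-4-oxochroman-3-yl}-2-(4-methoxyphenyl)-4-oxochromane-3-carboxylate (C3–C3'' bond trans to the 2-anisyl group) | COc1ccc([C@H]2Oc3cc(OCc4ccccc4)cc(OCc4ccccc4)c3C(=O)[C@]2(C(=O)OC(C)(C)C)[C@@H]2C(=O)c3c(OCc4ccccc4)cc(OCc4ccccc4)cc3O[C@H]2c2ccc(OCc3ccccc3)cc2)cc1 | intermediate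
13 | (2R,3S)-5,7-bis(benzyloxy)-3-{(2R,3S)-5,7-bis(benzyloxy)-2-[4-(benzyloxy)phenyl]-4-oxochroman-3-yl}-2-(4-methoxyphenyl)-4-oxochromane-3-carboxylic acid (not isolated) | COc1ccc([C@H]2Oc3cc(OCc4ccccc4)cc(OCc4ccccc4)c3C(=O)[C@]2(C(=O)O)[C@@H]2C(=O)c3c(OCc4ccccc4)cc(OCc4ccccc4)cc3O[C@H]2c2ccc(OCc3ccccc3)cc2)cc1 | intermediate
14 | (2R)-5,7-bis(benzyloxy)-3-{(2R,3S)-5,7-bis(benzyloxy)-2-[4-(benzyloxy)phenyl]-4-oxochroman-3-yl}-2-(4-methoxyphenyl)-2H-chromen-4-ol (C3=C4 enol, not isolated) | COc1ccc([C@H]2Oc3cc(OCc4ccccc4)cc(OCc4ccccc4)c3C(O)=C2[C@@H]2C(=O)c3c(OCc4ccccc4)cc(OCc4ccccc4)cc3O[C@H]2c2ccc(OCc3ccccc3)cc2)cc1 | intermediate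
15 | (2S,3S)-5,7-bis(benzyloxy)-3-{(2R,3S)-5,7-bis(benzyloxy)-2-[4-(benzyloxy)phenyl]-4-oxochroman-3-yl}-2-(4-methoxyphenyl)chroman-4-one | COc1ccc([C@H]2Oc3cc(OCc4ccccc4)cc(OCc4ccccc4)c3C(=O)[C@H]2[C@@H]2C(=O)c3c(OCc4ccccc4)cc(OCc4ccccc4)cc3O[C@H]2c2ccc(OCc3ccccc3)cc2)cc1 | intermediate
16 | (2S,3S)-5,7-dihydroxy-3-[(2R,3S)-5,7-dihydroxy-2-(4-hydroxyphenyl)-4-oxochroman-3-yl]-2-(4-methoxyphenyl)chroman-4-one | COc1ccc([C@H]2Oc3cc(O)cc(O)c3C(=O)[C@H]2[C@@H]2C(=O)c3c(O)cc(O)cc3O[C@H]2c2ccc(O)cc2)cc1 | target

Total step count: 10. Longest linear sequence: 8 steps (1, 2, 5, 6, 7, 8, 9, 10).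

**Steps most likely to fail**

Step 8. The bimolecular addition of the hindered tertiary radical may be too slow. Protodesilylation or direct oxidation of the enol silane, radical dimerisation, or β-scission of the ring C2–O bond of the radical (with loss of the C2 configuration) could then take over. The fallback makes the union intramolecular on a temporary silicon tether (oxidative coupling of a silyl bis-enol ether). It sets out from 10 and 6. Compound 10 is enolised softly with iPr2Si(OTf)2/Et3N (CH2Cl2, –78 °C) and the resulting enol silyl triflate is intercepted with the enol form of 6, giving the unsymmetrical diisopropylsilylene bis-enol ether of 6 and 10 F1. Oxidation with CAN/NaHCO3 (MeCN/EtCN, –10 °C) should generate the radical cation, which closes through a seven-membered transition state, again anti to the C2'' aryl group. After loss of the silicon the sequence comes back to the route at 12.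

Step 9. Protonation of the enol may show poor facial selectivity, or acid-mediated re-enolisation may epimerise C3 to the more stable trans arrangement. The fallback replaces the acidic ketonisation by reagent-controlled protonation of a discrete, regiodefined enol silane. It sets out from 12. TMSOTf/2,6-lutidine (CH2Cl2, 0 °C) should exchange the tert-butyl for a silyl ester, giving the trimethylsilyl ester of acid 13 F2. Warming (toluene, 60–90 °C) should induce decarboxylation with silyl transfer to oxygen, giving the C3=C4 trimethylsilyl enol ether of the A half F3. Protonation at –78 °C with a Lewis acid-assisted Brønsted acid (SnCl4·BINOL, toluene, the BINOL antipode chosen to reinforce attack anti to the anisyl group) comes back to the route at 15.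

Step 4. Background (uncatalysed or amine-only) cyclisation of the hindered 2,6-dioxygenated benzoyl substrate may erode the enantiomeric purity at C2. The fallback sets C2 by asymmetric conjugate arylation instead. It sets out from 3. Heating with DMF dimethyl acetal (toluene, 80 °C) should give, by enaminone formation and cyclisation, the chromone ester tert-butyl 5,7-bis(benzyloxy)-4-oxo-4H-chromene-3-carboxylate F4. Pd(OCOCF3)2/t-BuPyOx- or Rh(I)/chiral diene-catalysed 1,4-addition of 4-methoxyphenylboronic acid (ligand antipode chosen for 2S) comes back to the route at 6.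

**Further compounds**

F1 | step 8 | unsymmetrical diisopropylsilylene bis-enol ether joining O4 of the enol of 6 and O4'' of the enol of 10 | COc1ccc([C@H]2Oc3cc(OCc4ccccc4)cc(OCc4ccccc4)c3C(O[Si](C(C)C)(C(C)C)OC3=C[C@H](c4ccc(OCc5ccccc5)cc4)Oc4cc(OCc5ccccc5)cc(OCc5ccccc5)c34)=C2C(=O)OC(C)(C)C)cc1
F2 | step 9 | trimethylsilyl ester of acid 13 | COc1ccc([C@H]2Oc3cc(OCc4ccccc4)cc(OCc4ccccc4)c3C(=O)[C@]2(C(=O)O[Si](C)(C)C)[C@@H]2C(=O)c3c(OCc4ccccc4)cc(OCc4ccccc4)cc3O[C@H]2c2ccc(OCc3ccccc3)cc2)cc1
F3 | step 9 | C3=C4 trimethylsilyl enol ether of the A half of 15 | COc1ccc([C@H]2Oc3cc(OCc4ccccc4)cc(OCc4ccccc4)c3C(O[Si](C)(C)C)=C2[C@@H]2C(=O)c3c(OCc4ccccc4)cc(OCc4ccccc4)cc3O[C@H]2c2ccc(OCc3ccccc3)cc2)cc1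
F4 | step 4 | tert-butyl 5,7-bis(benzyloxy)-4-oxo-4H-chromene-3-carboxylate | CC(C)(C)OC(=O)C1=COc2cc(OCc3ccccc3)cc(OCc3ccccc3)c2C1=O
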